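**Retrosynthetic overview**

- Target 19 is the benzoate of a C9 carbinol, which comes from the C9 aryl ketone by reagent-controlled transfer hydrogenation.
- Structural feature: in ring B (C4a, spiro C5, C6, C7, C8, C9, C9a) the carbons C9, C8, C7 and the methyl carbon on C7 form a four-carbon unit that can be folded into a 2-methyl-3-alkylcyclobutanone, with C9 as the carbonyl and the future C7 methyl as the ring CH2.
- Key disconnection: C9–C9a is formed and C9–CH2 is broken when a C9a arylboronate adds to that cyclobutanone under rhodium catalysis and the alkoxide undergoes beta-carbon elimination; this closes ring B last.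
- The cyclobutanone comes from an auxiliary-controlled keteniminium (2+2) cycloaddition on the allyl group of a 4-allyl-4-aryl-2,6-dimethoxycyclohexadienone (sets C7); the boronate comes from an aryl triflate.
- The dienone (ring C, quaternary C5) comes from oxidative para-allylation of a biaryl phenol, and the biaryl from a bromide-selective Suzuki coupling. Ring order: A is bought, C is coupled and then dearomatised, the cyclobutane is built, and ring B is closed at its expense.

Key step: step 8

**Remarks on the chemistry**

- The enantiomer of the pyrrolidine auxiliary that gives the (3S) cyclobutanone in step 6 is chosen by trial.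
- Quaternary C5 is made by an irreversible oxidative allylation at low temperature and not by a thermal O-to-C allyl shift, because a 4,4-disubstituted dienone cannot tautomerise and would stay in equilibrium with its aryl allyl ether.
- C2 of the cyclobutanone is epimerisable; 13 and 14 are written as the more stable trans isomer, and any cis isomer converges on the same ketone 16 in step 8.

**Route**

Step 1
Reactants: 1 3,4,5-trimethoxyphenol
Product: 2 2-bromo-3,4,5-trimethoxyphenol
Conditions: NBS (1.0 equiv), CH2Cl2, −78 → 0 °C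
Reagents that add atoms: N-bromosuccinimide, O=C1CCC(=O)N1Br
Why: Electrophilic aromatic bromination; the two free ring positions are equivalent and both lie ortho to the hydroxyl group, so one equivalent of NBS at low temperature should stop at the monobromide.

Step 2
Reactants: 2 2-bromo-3,4,5-trimethoxyphenol
Product: 3 2-bromo-3,4,5-trimethoxyphenyl trifluoromethanesulfonate
Conditions: Tf2O, pyridine, CH2Cl2, 0 °C
Reagents that add atoms: trifluoromethanesulfonic anhydride, O=S(=O)(OS(=O)(=O)C(F)(F)F)C(F)(F)F
Why: O-sulfonylation of the phenol; the triflate masks the oxygen that later becomes the boronate at C9a.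

Step 3
Reactants: 3 2-bromo-3,4,5-trimethoxyphenyl trifluoromethanesulfonate; 4 4-hydroxy-3,5-dimethoxyphenylboronic acid pinacol ester
Product: 5 2-(4-hydroxy-3,5-dimethoxyphenyl)-3,4,5-trimethoxyphenyl trifluoromethanesulfonate
Conditions: Pd2(dba)3 (2 mol %), [HP(t-Bu)3]BF4 (8 mol %), KF, THF/H2O (20:1), 25–40 °C
Reagents that add atoms: none
Why: Suzuki–Miyaura coupling; monoligated zerovalent palladium with tri-tert-butylphosphine inserts into C–Br and leaves an aryl triflate untouched, and the boronate has no ortho substituent and tolerates its free phenol.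

Step 4
Reactants: 5 biaryl phenol triflate; 6 allyltrimethylsilane
Product: 7 2-(1-allyl-3,5-dimethoxy-4-oxocyclohexa-2,5-dien-1-yl)-3,4,5-trimethoxyphenyl trifluoromethanesulfonate
Conditions: PhI(OAc)2 (1.1 equiv), 6 (5 equiv), (CF3)2CHOH, −20 → 0 °C
Reagents that add atoms: none
Why: Oxidative Hosomi–Sakurai dearomatisation; PhI(OAc)2 in hexafluoroisopropanol turns the phenol into a phenoxenium ion stabilised by both methoxy groups, the allylsilane attacks its para carbon with loss of silicon, and C5 becomes quaternary but not stereogenic because the dienone is symmetric.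

Step 5
Reactants: 8 propionyl chloride; 9 trans-2,5-dimethylpyrrolidine, whichever enantiomer leads to the (3S) cyclobutanone in step 6
Product: 10 1-(trans-2,5-dimethylpyrrolidin-1-yl)propan-1-one
Conditions: Et3N, CH2Cl2, 0 °C → rt
Reagents that add atoms: none
Why: N-acylation of the secondary amine with the acid chloride; the C2-symmetric amine gives an amide whose keteniminium has only one reactive geometry.

Step 6
Reactants: 7 allyl dienone triflate; 10 chiral propionamide
Product: 13 2-[3,5-dimethoxy-1-{[(1S,2R)-2-methyl-3-oxocyclobutyl]methyl}-4-oxocyclohexa-2,5-dien-1-yl]-3,4,5-trimethoxyphenyl trifluoromethanesulfonate, via keteniminium triflate 11 (not isolated), via cyclobutaniminium triflate 12 (not isolated)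
Conditions: 10 (1.5 equiv), Tf2O (1.4 equiv), 2,4,6-collidine, ClCH2CH2Cl, −20 °C; then 7, 60 °C; then H2O, NaHCO3, 40 °C
Reagents that add atoms: water, O (carbonyl oxygen of 13); trifluoromethanesulfonic anhydride, O=S(=O)(OS(=O)(=O)C(F)(F)F)C(F)(F)F (triflate counter-ion of 11 and 12 only)
Why: Ghosez keteniminium (2+2) cycloaddition; the central keteniminium carbon bonds to the terminal alkene carbon and the methyl-bearing carbon to the internal one, which gives the 2-methyl-3-alkyl pattern, the C2-symmetric pyrrolidine selects the alkene face and so sets C3 (the future C7) as S, and the epimerisable C2 settles trans on hydrolysis.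

Step 7
Reactants: 13 triflate cyclobutanone
Product: 14 4-{[(1S,2R)-2-methyl-3-oxocyclobutyl]methyl}-2,6-dimethoxy-4-[2,3,4-trimethoxy-6-(4,4,5,5-tetramethyl-1,3,2-dioxaborolan-2-yl)phenyl]cyclohexa-2,5-dien-1-one
Conditions: B2pin2, PdCl2(dppf) (5 mol %), dppf, KOAc, 1,4-dioxane, 80 °C
Reagents that add atoms: bis(pinacolato)diboron, CC1(C)OB(OC1(C)C)B1OC(C)(C)C(C)(C)O1
Why: Miyaura borylation of the aryl triflate; KOAc is too weak to disturb the cyclobutanone or the dienone, and the step is placed after the cycloaddition because zerovalent palladium could otherwise ionise the allyl–C5 bond with rearomatisation.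

Step 8
Reactants: 14 boronate cyclobutanone
Product: 16 (7R,8S)-2,3,3',4,5'-pentamethoxy-7,8-dimethyl-7,8-dihydro-6H-spiro[benzo[7]annulene-5,1'-cyclohexa[2,5]diene]-4',9-dione, via cis-dimethyl spiro ketone 15 (not isolated)
Conditions: [Rh(OH)(cod)]2 (5 mol %), K3PO4, 1,4-dioxane/H2O (10:1), 80 °C; then DBU (0.2 equiv), 25 °C
Reagents that add atoms: none
Why: Proposed new method: the hydroxo-rhodium complex transmetalates with the C9a boronate, the monovalent aryl-rhodium adds to the strained cyclobutanone carbonyl C9 to give a benzo-fused bicyclo[4.1.1]octanolate, strain-driven beta-carbon elimination breaks the C9–CH2 bond, and water protonates the primary alkyl-rhodium to the C7 methyl and regenerates Rh–OH. The closest known reaction type is the rhodium-catalysed addition of an ortho-boryl aryl group bound directly to C3 of a cyclobutanone followed by beta-carbon elimination to a 1-indanone, together with the intermolecular arylboronic acid addition/ring-opening of cyclobutanones; the longer tether and the seven-membered ring are new, although the bridged alkoxide is less strained than the bicyclo[2.1.1] one of the known case. Ring B closes by a 7-exo-trig 1,2-addition of C9a to C9 and remains as a monocyclic seven-membered ketone once the one-carbon bridge is cut. No stereocentre is created: C7 is the cyclobutanone C3 carried over unchanged, and C8, now alpha to the aryl ketone, is moved by enolisation (K3PO4, then DBU) from the kinetic cis-dimethyl ketone 15 to the trans isomer 16, expected to be the more stable with both methyl groups pseudo-equatorial. The step needs cleavage of C9–CH2 rather than C9–C8, which the preference of beta-carbon elimination for a primary over a secondary alkyl-rhodium should secure, and it needs 1,2-addition to outrun protodeboronation, which the electrophilic strained ketone favours; the dienone is out of reach because attack on its beta-carbon would close a four-membered ring.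

Step 9
Reactants: 16 trans-dimethyl spiro ketone
Product: 17 (7R,8S,9R)-9-hydroxy-2,3,3',4,5'-pentamethoxy-7,8-dimethyl-6,7,8,9-tetrahydrospiro[benzo[7]annulene-5,1'-cyclohexa[2,5]dien]-4'-one
Conditions: RuCl(p-cymene)[(R,R)-TsDPEN] (2 mol %), HCO2H/Et3N (5:2), CH2Cl2, 25 °C
Reagents that add atoms: none
Why: Noyori–Ikariya asymmetric transfer hydrogenation; the (R,R) catalyst delivers hydride to the Si face of the aryl ketone and sets C9 as R, trans to the C8 methyl, the acidic formate medium should not epimerise C8, and the dienone carbonyl, flanked by two methoxy-bearing carbons and with no aryl group, should be left alone.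

Step 10
Reactants: 17 C9 alcohol; 18 benzoyl chloride
Product: 19 (7R,8S,9R)-2,3,3',4,5'-pentamethoxy-7,8-dimethyl-4'-oxo-6,7,8,9-tetrahydrospiro[benzo[7]annulene-5,1'-cyclohexa[2,5]dien]-9-yl benzoate (CNP0201356.1)
Conditions: pyridine, DMAP (cat.), CH2Cl2, 0 °C → rt
Reagents that add atoms: none
Why: DMAP-catalysed O-acylation of the secondary benzylic alcohol, which keeps the C9 configuration because the C–O bond is not touched.

**Compound list**

1 | 3,4,5-trimethoxyphenol | COc1cc(O)cc(OC)c1OC | starting material
2 | 2-bromo-3,4,5-trimethoxyphenol | COc1cc(O)c(Br)c(OC)c1OC | intermediate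
3 | 2-bromo-3,4,5-trimethoxyphenyl trifluoromethanesulfonate | COc1cc(OS(=O)(=O)C(F)(F)F)c(Br)c(OC)c1OC | intermediate
4 | 4-hydroxy-3,5-dimethoxyphenylboronic acid pinacol ester | COc1cc(cc(OC)c1O)B1OC(C)(C)C(C)(C)O1 | starting material
5 | 2-(4-hydroxy-3,5-dimethoxyphenyl)-3,4,5-trimethoxyphenyl trifluoromethanesulfonate | COc1cc(cc(OC)c1O)-c1c(OS(=O)(=O)C(F)(F)F)cc(OC)c(OC)c1OC | intermediate
6 | allyltrimethylsilane | C=CC[Si](C)(C)C | starting material
7 | 2-(1-allyl-3,5-dimethoxy-4-oxocyclohexa-2,5-dien-1-yl)-3,4,5-trimethoxyphenyl trifluoromethanesulfonate | COC1=CC(CC=C)(C=C(OC)C1=O)c1c(OS(=O)(=O)C(F)(F)F)cc(OC)c(OC)c1OC | intermediate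
8 | propionyl chloride | CCC(=O)Cl | starting material
9 | trans-2,5-dimethylpyrrolidine (one enantiomer; the structures of 9–12 and F2 do not show the hand of this auxiliary) | CC1CCC(C)N1 | starting material
10 | 1-(trans-2,5-dimethylpyrrolidin-1-yl)propan-1-one | CCC(=O)N1C(C)CCC1C | intermediate
11 | trans-2,5-dimethyl-1-(prop-1-en-1-ylidene)pyrrolidinium triflate (keteniminium salt, not isolated) | CC=C=[N+]1C(C)CCC1C.[O-]S(=O)(=O)C(F)(F)F | intermediate
12 | cyclobutaniminium triflate from 7 and 11 (not isolated) | COC1=CC(C[C@H]2CC(=[N+]3C(C)CCC3C)[C@@H]2C)(C=C(OC)C1=O)c1c(OS(=O)(=O)C(F)(F)F)cc(OC)c(OC)c1OC.[O-]S(=O)(=O)C(F)(F)F | intermediate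
13 | 2-[3,5-dimethoxy-1-{[(1S,2R)-2-methyl-3-oxocyclobutyl]methyl}-4-oxocyclohexa-2,5-dien-1-yl]-3,4,5-trimethoxyphenyl trifluoromethanesulfonate (trans cyclobutanone) | COC1=CC(C[C@H]2CC(=O)[C@@H]2C)(C=C(OC)C1=O)c1c(OS(=O)(=O)C(F)(F)F)cc(OC)c(OC)c1OC | intermediate
14 | 4-{[(1S,2R)-2-methyl-3-oxocyclobutyl]methyl}-2,6-dimethoxy-4-[2,3,4-trimethoxy-6-(4,4,5,5-tetramethyl-1,3,2-dioxaborolan-2-yl)phenyl]cyclohexa-2,5-dien-1-one (key-step precursor) | COC1=CC(C[C@H]2CC(=O)[C@@H]2C)(C=C(OC)C1=O)c1c(B2OC(C)(C)C(C)(C)O2)cc(OC)c(OC)c1OC | intermediate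
15 | (7R,8R)-2,3,3',4,5'-pentamethoxy-7,8-dimethyl-7,8-dihydro-6H-spiro[benzo[7]annulene-5,1'-cyclohexa[2,5]diene]-4',9-dione (cis-dimethyl, not isolated) | COC1=CC2(C=C(OC)C1=O)C[C@@H](C)[C@@H](C)C(=O)c1cc(OC)c(OC)c(OC)c12 | intermediate
16 | (7R,8S)-2,3,3',4,5'-pentamethoxy-7,8-dimethyl-7,8-dihydro-6H-spiro[benzo[7]annulene-5,1'-cyclohexa[2,5]diene]-4',9-dione (trans-dimethyl, key-step product) | COC1=CC2(C=C(OC)C1=O)C[C@@H](C)[C@H](C)C(=O)c1cc(OC)c(OC)c(OC)c12 | intermediate
17 | (7R,8S,9R)-9-hydroxy-2,3,3',4,5'-pentamethoxy-7,8-dimethyl-6,7,8,9-tetrahydrospiro[benzo[7]annulene-5,1'-cyclohexa[2,5]dien]-4'-one | COC1=CC2(C=C(OC)C1=O)C[C@@H](C)[C@H](C)[C@@H](O)c1cc(OC)c(OC)c(OC)c12 | intermediate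
18 | benzoyl chloride | O=C(Cl)c1ccccc1 | starting material
19 | (7R,8S,9R)-2,3,3',4,5'-pentamethoxy-7,8-dimethyl-4'-oxo-6,7,8,9-tetrahydrospiro[benzo[7]annulene-5,1'-cyclohexa[2,5]dien]-9-yl benzoate | COC1=CC2(C=C(OC)C1=O)C[C@@H](C)[C@H](C)[C@@H](OC(=O)c1ccccc1)c1cc(OC)c(OC)c(OC)c12 | target

**Step count**

Total: 10 steps. Longest linear sequence: 9 steps (1 → 2 → 3 → 5 → 7 → 13 → 14 → 16 → 17 → 19); step 5 is a one-step side branch.

**Steps most likely to fail**

Step 8 (proposed new method). Transmetalation of the hindered boronate next to the quaternary carbon may be slow enough for protodeboronation to take over, the aryl-rhodium may be reluctant to close a seven-membered ring onto the ketone, or the alkyl-rhodium may undergo beta-hydride elimination before it is protonated. The fallback uses known reactions and closes ring B at C4a–C5 instead; it sets out from amide 10 (through its keteniminium salt 11) and returns at ketone 16. Commercially available 4-allyl-2,6-dimethoxyphenol is acetylated (Ac2O, pyridine) to 4-allyl-2,6-dimethoxyphenyl acetate F1. Cycloaddition with 11 of the appropriate hand under the conditions of step 6 gives the cyclobutaniminium triflate F2, and hydrolysis gives the trans cyclobutanone F3. The known intermolecular rhodium-catalysed addition/ring-opening with 3,4,5-trimethoxyphenylboronic acid (Rh(acac)(C2H4)2, P(t-Bu)3, Cs2CO3, dioxane, 100 °C) should then give the open-chain aryl ketone acetate F4, which already holds the C9–C9a bond and the C7 methyl. K2CO3 in MeOH removes the acetate to give the phenol ketone F5. PhI(OCOCF3)2 in CF3CH2OH at −40 °C (Kita-type oxidative phenol–arene coupling) joins the para carbon of the phenol to the arene position ortho to the acyl group, which should give spiro ketone 15, and DBU equilibrates this to 16.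

Step 4. The phenoxenium ion may be captured at a methoxy-bearing ortho carbon instead of the para carbon, or the electron-rich biaryl may be over-oxidised. The fallback sets out from 5 and returns at 7. O-Allylation (allyl bromide, K2CO3, DMF, 25 °C) gives the aryl allyl ether F6. Heating (N,N-diethylaniline, 170 °C) starts a Claisen–Cope relay: a (3,3) shift to a methoxy-bearing ortho carbon gives the racemic ortho-dienone F7 (not isolated), and a second (3,3) shift moves the allyl group to the para carbon. Because 7 cannot tautomerise this relay is an equilibrium, so recovered F6 would be resubmitted.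

Step 6. Facial selectivity may be poor, since the new stereocentre sits on a monosubstituted alkene remote from the auxiliary, and the keteniminium ion may be diverted to the dienone oxygen. The fallback sets out from 7 and returns at 13. N,N-Dimethylpropanamide, Tf2O and collidine give the achiral keteniminium triflate F8, which with 7 gives the racemic cyclobutaniminium triflate F9; hydrolysis gives the racemic trans cyclobutanone, that is 13 together with its (2S,3R) enantiomer F10. Preparative chromatography on a chiral stationary phase separates the two, so C7 is secured by resolution instead of by induction.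

Further compounds
F1 | step 8 | 4-allyl-2,6-dimethoxyphenyl acetate | C=CCc1cc(OC)c(OC(C)=O)c(OC)c1
F2 | step 8 | cyclobutaniminium triflate from F1 and 11 | COc1cc(C[C@H]2CC(=[N+]3C(C)CCC3C)[C@@H]2C)cc(OC)c1OC(C)=O.[O-]S(=O)(=O)C(F)(F)F
F3 | step 8 | 2,6-dimethoxy-4-{[(1S,2R)-2-methyl-3-oxocyclobutyl]methyl}phenyl acetate | COc1cc(C[C@H]2CC(=O)[C@@H]2C)cc(OC)c1OC(C)=O
F4 | step 8 | 4-[(2R,3R)-2,3-dimethyl-4-oxo-4-(3,4,5-trimethoxyphenyl)butyl]-2,6-dimethoxyphenyl acetate | COc1cc(C[C@@H](C)[C@@H](C)C(=O)c2cc(OC)c(OC)c(OC)c2)cc(OC)c1OC(C)=O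
F5 | step 8 | (2R,3R)-4-(4-hydroxy-3,5-dimethoxyphenyl)-2,3-dimethyl-1-(3,4,5-trimethoxyphenyl)butan-1-one | COc1cc(C[C@@H](C)[C@@H](C)C(=O)c2cc(OC)c(OC)c(OC)c2)cc(OC)c1O
F6 | step 4 | 2-[4-(allyloxy)-3,5-dimethoxyphenyl]-3,4,5-trimethoxyphenyl trifluoromethanesulfonate | C=CCOc1c(OC)cc(cc1OC)-c1c(OS(=O)(=O)C(F)(F)F)cc(OC)c(OC)c1OC
F7 | step 4 | racemic 2-(5-allyl-3,5-dimethoxy-4-oxocyclohexa-1,2-dien-1-yl type ortho-dienone: 6-allyl-2,6-dimethoxy-4-aryl-cyclohexa-2,4-dienone, aryl = 2-triflyloxy-4,5,6-trimethoxyphenyl) | C=CCC1(OC)C=C(C=C(OC)C1=O)c1c(OS(=O)(=O)C(F)(F)F)cc(OC)c(OC)c1OC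
F8 | step 6 | N,N-dimethyl-N-(prop-1-en-1-ylidene)ammonium triflate | CC=C=[N+](C)C.[O-]S(=O)(=O)C(F)(F)F
F9 | step 6 | racemic trans N,N-dimethylcyclobutaniminium triflate from 7 and F8 (one enantiomer drawn) | COC1=CC(C[C@H]2CC(=[N+](C)C)[C@@H]2C)(C=C(OC)C1=O)c1c(OS(=O)(=O)C(F)(F)F)cc(OC)c(OC)c1OC.[O-]S(=O)(=O)C(F)(F)F
F10 | step 6 | (2S,3R) enantiomer of 13 | COC1=CC(C[C@@H]2CC(=O)[C@H]2C)(C=C(OC)C1=O)c1c(OS(=O)(=O)C(F)(F)F)cc(OC)c(OC)c1OC
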